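## The problem

Caraganin B (19) is a 5-hydroxy-7-methoxyisoflavone whose resorcinol ring B carries at C5' a (1R,2E)-1-(4-hydroxyphenyl)-3-(2,4-dimethoxyphenyl)allyl group. The skeleton is held together by three kinds of bond: the C3–C1' bond between the pyranone (ring C) and ring B, the sp3 methine that joins ring B, the 4-hydroxyphenyl ring and the vinyl group, and the E double bond to the 2,4-dimethoxyphenyl ring. The methine is the only stereocenter. Nothing else in the molecule can relay chirality to it, so it must be set by a catalyst, and once made it should not meet strong base, because it is doubly benzylic and allylic. Ring A carries a free, chelated 5-OH beside a 7-OMe, so its two oxygens have to be distinguished.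

The finished molecule is fragile in several directions. Acid protonates the electron-rich styrene to a 2,4-dimethoxybenzyl cation, which the neighbouring 4'-OH would trap as a flavan. Oxidants such as trivalent thallium or quinones attack the styrene. Hydrogenolysis saturates it. Hydroxide, alkoxide and hydride add to C2 of the isoflavone. The last step therefore has to be neutral and non-reductive.

The feature that invites the key step is the C3–C1' bond itself. It joins the α-carbon of an aryl ketone to an aryl ring with oxygens at 2' and 4', that is, to a very good migrating group. An (E)-2'-hydroxychalcone carries this ring on its β-carbon, one 1,2-shift away, with the 2'-hydroxyl placed to close O1–C2.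

## Retrosynthesis

**19 to 18.** Only O–Si bonds are cut. Because acid, strong base and hydrogen are all excluded at the end, the phenols of ring B and of the 4-hydroxyphenyl ring are carried as aryl silyl ethers, which buffered fluoride removes near neutrality. The chelated 5-OH needs no protection. The penultimate compound is the tris-silyl ether 18.

**18 to 17 to 16.** The E double bond is traced to a 1,2-elimination of the benzylic alcohol 17, and 17 to the ketone 16. The obvious neighbour, olefination of a diarylacetaldehyde, would place the stereocenter α to a carbonyl group, where it racemises, and would raise an E/Z question. A 2,4-dimethoxybenzylic alcohol, in contrast, can lose water only towards the conjugated styrene. The alkene problem thus becomes a β,β-diaryl ketone. What is asked of the forward steps is reduction of an aryl ketone beside an isoflavone and dehydration without a long-lived cation.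

**16 to 14 and 15.** The aryl–C bond at the stereocenter is cut. Conjugate arylation of enone 14 with boronic acid 15 under rhodium–bisphosphine catalysis sets the centre by catalyst control. Adding the simple 4-silyloxyphenyl group is preferred to the reverse polarity, which would need a boron substituent on the fully elaborated ring B. The precursor 14 is achiral and planar. The reaction must choose one face of the acyclic enone and leave the α-arylated C2=C3 bond of the isoflavone alone.

**14 to 10 and 12.** The enone double bond is cut to aldehyde 10 and the keto-stabilised phosphonium salt 12, which comes from bromoketone 11. A base-mediated aldol condensation would make the same bond but would expose the isoflavone to hydroxide. The Wittig reaction is neutral and E-selective.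

**10 to 9.** This is a protecting-group exchange. Acetal ethers are needed early because step 3 uses hydroxide, but they can only be removed by acid, which the finished molecule cannot tolerate. A single set of acetal groups carried to the end would therefore have to survive the acid of the ring closure and then be removed under forcing conditions. It is safer to let the key step's acid strip them at the aldehyde stage, where no styrene exists, and to silylate triol 9 to 10.

**9 to 5 (key disconnection).** C3–C1' and O1–C2 are cut, which opens ring C to the 2'-hydroxychalcone 5 with ring B on the β-carbon. The alternatives for C3–C1', cross-coupling of a 3-halochromone or a deoxybenzoin with a one-carbon insertion, each need a separately functionalised ring B partner made in several steps. The chalcone comes from one condensation of two simple pieces. The forward reaction must give aryl migration and no other oxidative pathway. That requires the extra formyl group of ring B to be masked as an acetal and the step to be run before the styrene exists.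

**5 to 4 and 2; 2 to 1; 4 to 3.** The chalcone is cut at its double bond (Claisen–Schmidt). Acetophenone 4 inherits the 5-OH/7-OMe pattern of the target from 3: one hydroxyl is capped, the other stays free for ring closure. Dialdehyde 2 is the bis-MOM ether of 1. Its two formyl groups are equivalent, so mono-condensation is only statistically controlled. This is accepted for the sake of brevity and answered by an excess of recoverable 2.

## Roads not taken

**Alternative 1:** Ring A is removed entirely (C4a–C5, C5–C6, C7–C8, C8–C8a), leaving pyranonyl diazoketone A1 and methoxyacetylene A2. On long-wavelength irradiation A1 undergoes the Wolff shift (C8–C8a). The ketene takes up A2 in a [2+2] cycloaddition (C5–C6, C7–C8), and four-electron opening followed by six-electron electrocyclisation (C4a–C5) gives tris-O-TIPS caraganin B A3, one fluoride step from the target.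
- Merits: the 5-OH/7-OMe pattern arises regiospecifically from the polarity of the ynol ether, with no protection on ring A. The isoflavone is formed last and never meets the base, hydride or rhodium chemistry of the side chain. No thallium is used.
- Weak points: A1 already contains the complete stereodefined triarylpropene, so the whole asymmetric side-chain synthesis must be carried out on a 5-aryl-4-pyranone-2-carboxylic acid derivative that is itself a multistep target. The annulation must use the enol-ether double bond of a cross-conjugated pyranone as the vinyl part of the ketene, a substrate type for which it is not established. Irradiation of a molecule holding a styrene and a pyranone invites E/Z isomerisation and cycloaddition. A2 is volatile and unstable.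
- Comparison: this road is better in steps after the key step (one against seven) and in protecting-group economy on ring A. The chosen plan sets against this a key step with direct precedent, run at step 4 on a compound three steps from cheap materials, so that a failure costs little.

**Alternative 2:** C4–C4a and O1–C2 are cut, giving aryl ester A4, the 3,5-dimethoxyphenyl ester of an α-aryl-β-methoxyacrylic acid. BF3·OEt2 moves the acyl group to the ortho carbon (Fries shift), and the freed phenol displaces methanol at C2 to give bromo isoflavone A5.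
- Merits: it is convergent and thallium-free, and the bromine marks C5' unambiguously, so there is no statistical step.
- Weak points: ring A arrives as the 5,7-dimethyl ether and needs a selective, chelation-controlled 5-O-demethylation. The isopropyl ethers of A5 come off only with strong Lewis acid, which the finished styrene and 4'-phenol cannot stand, so a protecting-group exchange is needed here as well. The Fries shift can also go to the para carbon between the two methoxy groups, giving a ketone that cannot cyclise. The bromide of A5 must still be turned into the formyl group or coupled before the same side-chain chemistry begins.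
- Comparison: this road is better on toxicity and on the desymmetrisation problem, and equal in the side-chain steps. The chosen plan sets against this the inherited 5-OH/7-OMe pattern and an aldehyde already in place, which saves the demethylation and the bromide-to-carbon step.

**Alternative 3:** O1–C8a and C4–C4a are cut, giving silylaryl triflate A6 and acrylic acid A7. CsF releases the aryne from A6. The carboxylate of A7 adds at the aryne carbon remote from the flanking methoxy group, the aryl anion takes the acyl group (net insertion into the C–O bond), and the phenoxide displaces methoxide at C2 to give tris-O-allyl 5-O-methyl caraganin B A8.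
- Merits: it is the most convergent road. The side chain and stereocenter are complete before the ring is made, the methoxy group steers the regiochemistry to the correct 5,7-pattern, the conditions are mild and non-oxidative, and the allyl ethers can be removed with zerovalent palladium under neutral conditions.
- Weak points: simple O-arylation of the acid without acyl transfer competes with the insertion. A8 still carries a 5-OMe, whose Lewis-acid cleavage falls on the acid-sensitive final skeleton. A7 demands the asymmetric side-chain chemistry on an arylacetic acid plus its conversion to the β-methoxyacrylate, and A6 takes several steps.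
- Comparison: this road is as good or better in convergence and in sparing the isoflavone the side-chain steps. The chosen plan sets against this a ring A that needs no late demethylation, a ring-forming step with close precedent, and a neutral last step.

Key step: step 4

Remark: the sense of induction in step 8 is assigned by analogy with (E)-configured acyclic enones and enoates, and 11 and 15 are taken as purchased (11 is one α-bromination from 2',4'-dimethoxyacetophenone, 15 one silylation from 4-hydroxyphenylboronic acid).

## Route

Step 1
Reactants: 1 4,6-dihydroxybenzene-1,3-dicarbaldehyde (4,6-dihydroxyisophthalaldehyde)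
Product: 2 4,6-bis(methoxymethoxy)benzene-1,3-dicarbaldehyde
Conditions: MOMCl (3 equiv), iPr2NEt (4 equiv), CH2Cl2, 0 °C to rt
Reagents that add atoms: chloromethyl methyl ether, COCCl
Why: O-Alkylation of both hydrogen-bonded salicylaldehyde hydroxyls by the reactive α-chloro ether (Williamson type); the MOM ethers withstand the hydroxide of step 3 and fall off in the acid stage of step 4.

Step 2
Reactants: 3 1-(2,6-dihydroxy-4-methoxyphenyl)ethan-1-one
Product: 4 1-[2-hydroxy-4-methoxy-6-(methoxymethoxy)phenyl]ethan-1-one
Conditions: MOMCl (1.1 equiv), iPr2NEt (1.5 equiv), CH2Cl2, 0 °C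
Reagents that add atoms: chloromethyl methyl ether, COCCl
Why: The two hydroxyls of 3 are equivalent; after the first O-alkylation the remaining one is locked in a hydrogen bond to the acetyl oxygen and is much less nucleophilic, so the reaction should stop at the mono-ether, leaving the hydroxyl needed for ring closure.

Step 3
Reactants: 4 1-[2-hydroxy-4-methoxy-6-(methoxymethoxy)phenyl]ethan-1-one; 2 4,6-bis(methoxymethoxy)benzene-1,3-dicarbaldehyde
Product: 5 5-{(1E)-3-[2-hydroxy-4-methoxy-6-(methoxymethoxy)phenyl]-3-oxoprop-1-en-1-yl}-2,4-bis(methoxymethoxy)benzaldehyde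
Conditions: KOH (50% aq.), EtOH, 0 °C to rt; 2 in threefold excess, recovered
Reagents that add atoms: none
Why: Claisen–Schmidt condensation (aldol addition, then E1cB loss of water) gives the E enone. The two formyl groups of 2 are equivalent and not conjugated with each other, so mono-condensation is secured statistically by the excess of 2, which is recovered.

Step 4
Reactants: 5 5-{(1E)-3-[2-hydroxy-4-methoxy-6-(methoxymethoxy)phenyl]-3-oxoprop-1-en-1-yl}-2,4-bis(methoxymethoxy)benzaldehyde
Product: 9 2,4-dihydroxy-5-(5-hydroxy-7-methoxy-4-oxo-4H-chromen-3-yl)benzaldehyde, via chalcone dimethyl acetal 6 (not isolated), via rearranged keto bis-acetal 7 (not isolated), via MOM-protected isoflavone acetal 8 (not isolated)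
Conditions: HC(OMe)3/MeOH (1:3), camphorsulfonic acid (5 mol %), rt; then Tl(NO3)3·3H2O (1.2 equiv), rt; filter off TlNO3; then 3 M aq. HCl/MeOH, 55 °C
Reagents that add atoms: water, O
Why: The orthoformate first turns the free formyl group into its dimethyl acetal (6), so that ring B meets the oxidant as a 2,4-dialkoxyphenyl group without a conjugated acceptor. Trivalent thallium then adds to the enone double bond with methanol entering at the β-carbon; the C–Tl bond at the α-carbon ionises with loss of monovalent thallium while ring B bridges as a phenonium ion and ends on the α-carbon, forming C3–C1' and leaving the β-carbon as a dimethyl acetal (7). This is the known oxidative 1,2-aryl rearrangement of 2'-hydroxychalcones by Tl(NO3)3 in methanol, the laboratory counterpart of the isoflavone synthase shift. Acid ionises the acetal of 7, the 2'-hydroxyl attacks the oxocarbenium carbon (6-exo-trig) to form O1–C2, and loss of methanol gives the pyranone ring (8). Continued warming in aqueous methanolic HCl removes the three MOM groups and hydrolyses the aryl acetal, so one operation should deliver triol aldehyde 9, whose formyl oxygen then comes from water. No stereocenter is formed, since the α-carbon of 7 becomes sp2. The step needs aryl migration in preference to aurone formation through attack of the 2'-hydroxyl and to aroyl or hydride shift; the alkoxy groups ortho and para to the migrating carbon and the masking of the formyl group secure this, and the step is placed before any styrene exists because trivalent thallium would attack it.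

Step 5
Reactants: 9 2,4-dihydroxy-5-(5-hydroxy-7-methoxy-4-oxo-4H-chromen-3-yl)benzaldehyde
Product: 10 5-(5-hydroxy-7-methoxy-4-oxo-4H-chromen-3-yl)-2,4-bis[(triisopropylsilyl)oxy]benzaldehyde
Conditions: TIPSCl (2.5 equiv), imidazole (5 equiv), DMF, rt to 40 °C
Reagents that add atoms: chlorotriisopropylsilane, CC(C)[Si](Cl)(C(C)C)C(C)C
Why: Phenol silylation; the 5-OH is chelated to the C4 carbonyl and should stay free, as in the target, while the two hydroxyls of ring B receive groups that buffered fluoride removes in step 11.

Step 6
Reactants: 11 2-bromo-1-(2,4-dimethoxyphenyl)ethan-1-one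
Product: 12 [2-(2,4-dimethoxyphenyl)-2-oxoethyl]triphenylphosphonium bromide
Conditions: PPh3 (1.05 equiv), toluene, 60 °C
Reagents that add atoms: triphenylphosphine, c1ccc(cc1)P(c1ccccc1)c1ccccc1
Why: SN2 displacement of the activated α-bromo ketone by the phosphine; the salt should crystallise from toluene.

Step 7
Reactants: 10 5-(5-hydroxy-7-methoxy-4-oxo-4H-chromen-3-yl)-2,4-bis[(triisopropylsilyl)oxy]benzaldehyde; 12 [2-(2,4-dimethoxyphenyl)-2-oxoethyl]triphenylphosphonium bromide
Product: 14 (2E)-1-(2,4-dimethoxyphenyl)-3-{5-(5-hydroxy-7-methoxy-4-oxo-4H-chromen-3-yl)-2,4-bis[(triisopropylsilyl)oxy]phenyl}prop-2-en-1-one, via phosphorus ylide 13 (not isolated)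
Conditions: Et3N (1.5 equiv), toluene, 100 °C
Reagents that add atoms: none
Why: Wittig reaction of a keto-stabilised ylide, which gives the E enone; the ylide is too weak a base and nucleophile to open the isoflavone, which a hydroxide-mediated condensation at this stage would do.

Step 8
Reactants: 14 (2E)-1-(2,4-dimethoxyphenyl)-3-{5-(5-hydroxy-7-methoxy-4-oxo-4H-chromen-3-yl)-2,4-bis[(triisopropylsilyl)oxy]phenyl}prop-2-en-1-one; 15 {4-[(tert-butyldimethylsilyl)oxy]phenyl}boronic acid
Product: 16 (3R)-3-{4-[(tert-butyldimethylsilyl)oxy]phenyl}-1-(2,4-dimethoxyphenyl)-3-{5-(5-hydroxy-7-methoxy-4-oxo-4H-chromen-3-yl)-2,4-bis[(triisopropylsilyl)oxy]phenyl}propan-1-one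
Conditions: [Rh(OH)((S)-BINAP)]2 (3 mol %), 15 (3 equiv), dioxane/H2O (10:1), 50 °C
Reagents that add atoms: none
Why: Hayashi–Miyaura reaction: transmetalation gives an aryl complex of monovalent rhodium, the enone inserts, and water releases the ketone. The 3R centre requires delivery of the aryl group to the Si face of C3 (also Si at C2), which is the face arylated by the (S)-BINAP complex in the quadrant model for (E)-configured acyclic acceptors; the ligand antipode would be used should the sense prove opposite. The trisubstituted, α-arylated C2=C3 bond of the isoflavone should not insert.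

Step 9
Reactants: 16 (3R)-3-{4-[(tert-butyldimethylsilyl)oxy]phenyl}-1-(2,4-dimethoxyphenyl)-3-{5-(5-hydroxy-7-methoxy-4-oxo-4H-chromen-3-yl)-2,4-bis[(triisopropylsilyl)oxy]phenyl}propan-1-one
Product: 17 (1RS,3R)-3-{4-[(tert-butyldimethylsilyl)oxy]phenyl}-1-(2,4-dimethoxyphenyl)-3-{5-(5-hydroxy-7-methoxy-4-oxo-4H-chromen-3-yl)-2,4-bis[(triisopropylsilyl)oxy]phenyl}propan-1-ol (both C1 epimers)
Conditions: NaBH4 (1.5 equiv), CeCl3·7H2O (1.5 equiv), MeOH/THF (2:1), −40 to 0 °C
Reagents that add atoms: none
Why: Luche reduction: cerium-activated methanol makes the borohydride a hard, 1,2-selective reagent, so the aryl ketone should be reduced while hydride addition at C2 of the isoflavone, the conjugate path by which borohydride alone attacks isoflavones, is suppressed. The carbinol centre is not controlled and need not be, since step 10 destroys it.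

Step 10
Reactants: 17 (1RS,3R)-3-{4-[(tert-butyldimethylsilyl)oxy]phenyl}-1-(2,4-dimethoxyphenyl)-3-{5-(5-hydroxy-7-methoxy-4-oxo-4H-chromen-3-yl)-2,4-bis[(triisopropylsilyl)oxy]phenyl}propan-1-ol
Product: 18 3-{5-[(1R,2E)-1-{4-[(tert-butyldimethylsilyl)oxy]phenyl}-3-(2,4-dimethoxyphenyl)prop-2-en-1-yl]-2,4-bis[(triisopropylsilyl)oxy]phenyl}-5-hydroxy-7-methoxy-4H-chromen-4-one
Conditions: Burgess reagent (methyl N-(triethylammoniosulfonyl)carbamate, 1.3 equiv), toluene, 50 °C
Reagents that add atoms: none
Why: Burgess dehydration through the sulfamate ester (syn elimination with benzylic ion-pair character); the conformer with the aryl and diarylmethyl groups anti leads to the E styrene from either epimer, and the neutral medium avoids a free 2,4-dimethoxybenzyl cation that the 4'-oxygen could trap. The chelated 5-OH is far less reactive toward the reagent than the secondary alcohol, and the stereocenter is not involved.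

Step 11
Reactants: 18 3-{5-[(1R,2E)-1-{4-[(tert-butyldimethylsilyl)oxy]phenyl}-3-(2,4-dimethoxyphenyl)prop-2-en-1-yl]-2,4-bis[(triisopropylsilyl)oxy]phenyl}-5-hydroxy-7-methoxy-4H-chromen-4-one
Product: 19 caraganin B, 3-{5-[(1R,2E)-3-(2,4-dimethoxyphenyl)-1-(4-hydroxyphenyl)prop-2-en-1-yl]-2,4-dihydroxyphenyl}-5-hydroxy-7-methoxy-4H-chromen-4-one
Conditions: Bu4NF (3.5 equiv), AcOH (3.5 equiv), THF, 0 °C
Reagents that add atoms: none
Why: Fluoride cleaves the three aryl silyl ethers, driven by Si–F bond formation; the acetic acid buffer keeps the medium near neutral, so the isoflavone (base), the styrene/4'-phenol pair (acid) and the doubly benzylic C–H should all be safe.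

## Compound list

1 | 4,6-dihydroxybenzene-1,3-dicarbaldehyde | O=Cc1cc(C=O)c(O)cc1O | starting material
2 | 4,6-bis(methoxymethoxy)benzene-1,3-dicarbaldehyde | COCOc1cc(OCOC)c(C=O)cc1C=O | intermediate
3 | 1-(2,6-dihydroxy-4-methoxyphenyl)ethan-1-one | CC(=O)c1c(O)cc(OC)cc1O | starting material
4 | 1-[2-hydroxy-4-methoxy-6-(methoxymethoxy)phenyl]ethan-1-one | COCOc1cc(OC)cc(O)c1C(C)=O | intermediate
5 | 5-{(1E)-3-[2-hydroxy-4-methoxy-6-(methoxymethoxy)phenyl]-3-oxoprop-1-en-1-yl}-2,4-bis(methoxymethoxy)benzaldehyde | COCOc1cc(OC)cc(O)c1C(=O)/C=C/c1cc(C=O)c(OCOC)cc1OCOC | intermediate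
6 | (2E)-3-[5-(dimethoxymethyl)-2,4-bis(methoxymethoxy)phenyl]-1-[2-hydroxy-4-methoxy-6-(methoxymethoxy)phenyl]prop-2-en-1-one | COCOc1cc(OC)cc(O)c1C(=O)/C=C/c1cc(C(OC)OC)c(OCOC)cc1OCOC | intermediate
7 | 2-[5-(dimethoxymethyl)-2,4-bis(methoxymethoxy)phenyl]-1-[2-hydroxy-4-methoxy-6-(methoxymethoxy)phenyl]-3,3-dimethoxypropan-1-one (racemic at C2) | COCOc1cc(OC)cc(O)c1C(=O)C(C(OC)OC)c1cc(C(OC)OC)c(OCOC)cc1OCOC | intermediate
8 | 3-[5-(dimethoxymethyl)-2,4-bis(methoxymethoxy)phenyl]-7-methoxy-5-(methoxymethoxy)-4H-chromen-4-one | COCOc1cc(OC)cc2occ(-c3cc(C(OC)OC)c(OCOC)cc3OCOC)c(=O)c12 | intermediate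
9 | 2,4-dihydroxy-5-(5-hydroxy-7-methoxy-4-oxo-4H-chromen-3-yl)benzaldehyde | COc1cc(O)c2c(c1)occ(-c1cc(C=O)c(O)cc1O)c2=O | intermediate
10 | 5-(5-hydroxy-7-methoxy-4-oxo-4H-chromen-3-yl)-2,4-bis[(triisopropylsilyl)oxy]benzaldehyde | COc1cc(O)c2c(c1)occ(-c1cc(C=O)c(O[Si](C(C)C)(C(C)C)C(C)C)cc1O[Si](C(C)C)(C(C)C)C(C)C)c2=O | intermediate
11 | 2-bromo-1-(2,4-dimethoxyphenyl)ethan-1-one | COc1ccc(C(=O)CBr)c(OC)c1 | starting material
12 | [2-(2,4-dimethoxyphenyl)-2-oxoethyl]triphenylphosphonium bromide | COc1ccc(C(=O)C[P+](c2ccccc2)(c2ccccc2)c2ccccc2)c(OC)c1.[Br-] | intermediate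
13 | 1-(2,4-dimethoxyphenyl)-2-(triphenyl-λ5-phosphanylidene)ethan-1-one | COc1ccc(C(=O)C=P(c2ccccc2)(c2ccccc2)c2ccccc2)c(OC)c1 | intermediate
14 | (2E)-1-(2,4-dimethoxyphenyl)-3-{5-(5-hydroxy-7-methoxy-4-oxo-4H-chromen-3-yl)-2,4-bis[(triisopropylsilyl)oxy]phenyl}prop-2-en-1-one | COc1ccc(C(=O)/C=C/c2cc(-c3coc4cc(OC)cc(O)c4c3=O)c(O[Si](C(C)C)(C(C)C)C(C)C)cc2O[Si](C(C)C)(C(C)C)C(C)C)c(OC)c1 | intermediate
15 | {4-[(tert-butyldimethylsilyl)oxy]phenyl}boronic acid | CC(C)(C)[Si](C)(C)Oc1ccc(B(O)O)cc1 | starting material
16 | (3R)-3-{4-[(tert-butyldimethylsilyl)oxy]phenyl}-1-(2,4-dimethoxyphenyl)-3-{5-(5-hydroxy-7-methoxy-4-oxo-4H-chromen-3-yl)-2,4-bis[(triisopropylsilyl)oxy]phenyl}propan-1-one | COc1ccc(C(=O)C[C@H](c2ccc(O[Si](C)(C)C(C)(C)C)cc2)c2cc(-c3coc4cc(OC)cc(O)c4c3=O)c(O[Si](C(C)C)(C(C)C)C(C)C)cc2O[Si](C(C)C)(C(C)C)C(C)C)c(OC)c1 | intermediate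
17 | (1RS,3R)-3-{4-[(tert-butyldimethylsilyl)oxy]phenyl}-1-(2,4-dimethoxyphenyl)-3-{5-(5-hydroxy-7-methoxy-4-oxo-4H-chromen-3-yl)-2,4-bis[(triisopropylsilyl)oxy]phenyl}propan-1-ol | COc1ccc(C(O)C[C@H](c2ccc(O[Si](C)(C)C(C)(C)C)cc2)c2cc(-c3coc4cc(OC)cc(O)c4c3=O)c(O[Si](C(C)C)(C(C)C)C(C)C)cc2O[Si](C(C)C)(C(C)C)C(C)C)c(OC)c1 | intermediate
18 | 3-{5-[(1R,2E)-1-{4-[(tert-butyldimethylsilyl)oxy]phenyl}-3-(2,4-dimethoxyphenyl)prop-2-en-1-yl]-2,4-bis[(triisopropylsilyl)oxy]phenyl}-5-hydroxy-7-methoxy-4H-chromen-4-one | COc1ccc(/C=C/[C@H](c2ccc(O[Si](C)(C)C(C)(C)C)cc2)c2cc(-c3coc4cc(OC)cc(O)c4c3=O)c(O[Si](C(C)C)(C(C)C)C(C)C)cc2O[Si](C(C)C)(C(C)C)C(C)C)c(OC)c1 | intermediate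
19 | caraganin B, 3-{5-[(1R,2E)-3-(2,4-dimethoxyphenyl)-1-(4-hydroxyphenyl)prop-2-en-1-yl]-2,4-dihydroxyphenyl}-5-hydroxy-7-methoxy-4H-chromen-4-one | COc1ccc(/C=C/[C@H](c2ccc(O)cc2)c2cc(-c3coc4cc(OC)cc(O)c4c3=O)c(O)cc2O)c(OC)c1 | target

## Step count and risk

Total step count: 11. Longest linear sequence: 9 steps (step 1 or 2, then 3, 4, 5, 7, 8, 9, 10, 11).

**Step 4 (key step).** The thallated enone may be diverted into attack by the free 2'-hydroxyl (aurone formation) if acetalisation of the formyl group is incomplete and ring B migrates too slowly. During the hot acid stage the liberated salicylaldehyde may also condense with the electron-rich phenolic rings.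

Fallback, setting out from 5: sodium acetate in refluxing ethanol closes ring C first by oxa-Michael addition to give flavanone F1. In HC(OMe)3 with catalytic H2SO4 this becomes flavanone dimethyl acetal F2. The trivalent iodine reagent PhI(OAc)2 then effects the known oxidative 2,3-aryl shift of flavanones: iodination of the enol ether at C3, migration of ring B from C2 assisted by the ring oxygen, and loss of iodobenzene and a proton. This gives 8, where the route is rejoined, and the acid stage of step 4 converts 8 into 9. In this variant ring closure precedes migration, no free phenol meets the oxidant, and thallium is avoided.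

**Step 8.** Insertion of the hindered enone, whose β-aryl group carries an ortho silyloxy substituent, may be slow. Protodeboronation of the electron-rich boronic acid would then consume the nucleophile, and facial discrimination on a chalcone-type acceptor may be poor.

Fallback, setting out from 10: Wittig reaction with (triphenylphosphoranylidene)acetaldehyde gives enal F3. Rhodium-catalysed addition of 15 with [RhCl(C2H4)2]2 and a C2-symmetric chiral bicyclo[2.2.2]octadiene ligand in aqueous dioxane, a combination well established for cinnamaldehydes, gives 3,3-diarylpropanal F4. The ligand enantiomer is chosen to arylate the same Si face. Addition of (2,4-dimethoxyphenyl)magnesium bromide (2.2 equiv, the first consumed by the 5-OH) in THF at −78 °C gives 17, where the route is rejoined. This variant needs neither the phosphonium salt nor the hydride step.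

**Step 9.** Hydride addition at C2 of the isoflavone (conjugate reduction, then over-reduction towards the isoflavan-4-ol) may compete, because the electron-rich, ortho-substituted aryl ketone is itself a slow acceptor.

Fallback, setting out from 16: KN(SiMe3)2 (2.1 equiv, the first deprotonating the 5-OH) and N-phenylbis(trifluoromethanesulfonimide) (1.05 equiv) in THF at −78 °C trap the Z enolate as (Z)-enol triflate F5. The chelated 5-phenoxide is far less nucleophilic than the enolate. Reduction with Pd(OAc)2/PPh3, HCO2H and Et3N in DMF at 60 °C (oxidative addition to zerovalent palladium, formate decarboxylation, reductive elimination with retention) gives the E styrene 18, where the route is rejoined. No hydride reagent and no benzylic cation are involved, and step 10 is bypassed as well.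

**Step 3.** Condensation at both formyl groups of 2, and a difficult separation of mono-chalcone, bis-chalcone and excess dialdehyde, may cost material.

Fallback, setting out from 4, with a ring B partner whose formyl groups are differentiated from the start: purchased 5-bromo-2,4-dihydroxybenzaldehyde F6 is converted with MOMCl and iPr2NEt into bis-MOM ether F7. HC(OMe)3 with catalytic pyridinium tosylate in methanol gives bromo acetal F8. Bromine–lithium exchange with n-BuLi at −78 °C followed by DMF gives mono-acetal aldehyde F9. Claisen–Schmidt condensation of F9 with 4 in a 1:1 ratio gives 6, where the route is rejoined. Compound 6 then enters step 4 already acetalised.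

## Further compounds

F1 | step 4 | 2-[5-formyl-2,4-bis(methoxymethoxy)phenyl]-7-methoxy-5-(methoxymethoxy)-2,3-dihydro-4H-chromen-4-one (racemic) | COCOc1cc(OC)cc2OC(c3cc(C=O)c(OCOC)cc3OCOC)CC(=O)c12
F2 | step 4 | 2-[5-(dimethoxymethyl)-2,4-bis(methoxymethoxy)phenyl]-7-methoxy-5-(methoxymethoxy)-2,3-dihydro-4H-chromen-4-one (racemic) | COCOc1cc(OC)cc2OC(c3cc(C(OC)OC)c(OCOC)cc3OCOC)CC(=O)c12
F3 | step 8 | (2E)-3-{5-(5-hydroxy-7-methoxy-4-oxo-4H-chromen-3-yl)-2,4-bis[(triisopropylsilyl)oxy]phenyl}prop-2-enal | COc1cc(O)c2c(c1)occ(-c1cc(/C=C/C=O)c(O[Si](C(C)C)(C(C)C)C(C)C)cc1O[Si](C(C)C)(C(C)C)C(C)C)c2=O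
F4 | step 8 | (3R)-3-{4-[(tert-butyldimethylsilyl)oxy]phenyl}-3-{5-(5-hydroxy-7-methoxy-4-oxo-4H-chromen-3-yl)-2,4-bis[(triisopropylsilyl)oxy]phenyl}propanal | O=CC[C@H](c1ccc(O[Si](C)(C)C(C)(C)C)cc1)c1cc(-c2coc3cc(OC)cc(O)c3c2=O)c(O[Si](C(C)C)(C(C)C)C(C)C)cc1O[Si](C(C)C)(C(C)C)C(C)C
F5 | step 9 | (1Z,3R)-3-{4-[(tert-butyldimethylsilyl)oxy]phenyl}-1-(2,4-dimethoxyphenyl)-3-{5-(5-hydroxy-7-methoxy-4-oxo-4H-chromen-3-yl)-2,4-bis[(triisopropylsilyl)oxy]phenyl}prop-1-en-1-yl trifluoromethanesulfonate | COc1ccc(/C(OS(=O)(=O)C(F)(F)F)=C/[C@H](c2ccc(O[Si](C)(C)C(C)(C)C)cc2)c2cc(-c3coc4cc(OC)cc(O)c4c3=O)c(O[Si](C(C)C)(C(C)C)C(C)C)cc2O[Si](C(C)C)(C(C)C)C(C)C)c(OC)c1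
F6 | step 3 | 5-bromo-2,4-dihydroxybenzaldehyde | O=Cc1cc(Br)c(O)cc1O
F7 | step 3 | 5-bromo-2,4-bis(methoxymethoxy)benzaldehyde | COCOc1cc(OCOC)c(C=O)cc1Br
F8 | step 3 | 1-bromo-5-(dimethoxymethyl)-2,4-bis(methoxymethoxy)benzene | COCOc1cc(OCOC)c(C(OC)OC)cc1Br
F9 | step 3 | 5-(dimethoxymethyl)-2,4-bis(methoxymethoxy)benzaldehyde | COCOc1cc(OCOC)c(C(OC)OC)cc1C=O
A1 | alternative 1 | 2-(diazoacetyl)-5-{5-[(1R,2E)-3-(2,4-dimethoxyphenyl)-1-{4-[(triisopropylsilyl)oxy]phenyl}prop-2-en-1-yl]-2,4-bis[(triisopropylsilyl)oxy]phenyl}-4H-pyran-4-one | COc1ccc(/C=C/[C@H](c2ccc(O[Si](C(C)C)(C(C)C)C(C)C)cc2)c2cc(-c3coc(C(=O)C=[N+]=[N-])cc3=O)c(O[Si](C(C)C)(C(C)C)C(C)C)cc2O[Si](C(C)C)(C(C)C)C(C)C)c(OC)c1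
A2 | alternative 1 | methoxyacetylene (methoxyethyne) | COC#C
A3 | alternative 1 | tris-O-triisopropylsilyl caraganin B | COc1ccc(/C=C/[C@H](c2ccc(O[Si](C(C)C)(C(C)C)C(C)C)cc2)c2cc(-c3coc4cc(OC)cc(O)c4c3=O)c(O[Si](C(C)C)(C(C)C)C(C)C)cc2O[Si](C(C)C)(C(C)C)C(C)C)c(OC)c1
A4 | alternative 2 | 3,5-dimethoxyphenyl 2-(5-bromo-2,4-diisopropoxyphenyl)-3-methoxyprop-2-enoate | COC=C(C(=O)Oc1cc(OC)cc(OC)c1)c1cc(Br)c(OC(C)C)cc1OC(C)C
A5 | alternative 2 | 3-(5-bromo-2,4-diisopropoxyphenyl)-5,7-dimethoxy-4H-chromen-4-one | COc1cc(OC)c2c(c1)occ(-c1cc(Br)c(OC(C)C)cc1OC(C)C)c2=O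
A6 | alternative 3 | 3,5-dimethoxy-2-(trimethylsilyl)phenyl trifluoromethanesulfonate | COc1cc(OC)c([Si](C)(C)C)c(OS(=O)(=O)C(F)(F)F)c1
A7 | alternative 3 | 2-{2,4-bis(allyloxy)-5-[(1R,2E)-1-[4-(allyloxy)phenyl]-3-(2,4-dimethoxyphenyl)prop-2-en-1-yl]phenyl}-3-methoxyprop-2-enoic acid | COc1ccc(/C=C/[C@H](c2ccc(OCC=C)cc2)c2cc(C(=COC)C(=O)O)c(OCC=C)cc2OCC=C)c(OC)c1
A8 | alternative 3 | tris-O-allyl 5-O-methyl caraganin B | COc1ccc(/C=C/[C@H](c2ccc(OCC=C)cc2)c2cc(-c3coc4cc(OC)cc(OC)c4c3=O)c(OCC=C)cc2OCC=C)c(OC)c1
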